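The earlier runs and the new flask are calculated on assumed constants; the scatter is artificial.

In the gamma run at 3.00 min, 58% target stood beside 14% substrate, and the question is what a flask with less enzyme and more time gives instead.

| flask | substrate | enzyme | remark | time |
|---|---|---|---|---|
| epsilon | 17 mM | 0.0045 mol% | run made earlier |  |
| gamma | 17 mM | 0.015 mol% | run made earlier |  |
| north-east | 17 mM | 0.011 mol% |  | 4.0 min |
| south | 17 mM | 0.003 mol% |  | 15 min |

| run | time / min | target / % | substrate / % |
|---|---|---|---|
| epsilon | 0.833 | 2 | 90 |
| epsilon | 1.50 | 10 | 84 |
| epsilon | 2.50 | 18 | 65 |
| epsilon | 3.00 | 18 | 66 |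
| epsilon | 4.00 | 22 | 56 |
| gamma | 0.833 | 18 | 73 |
| gamma | 1.50 | 34 | 48 |
| gamma | 2.50 | 54 | 21 |
| gamma | 3.00 | 58 | 14 |
| gamma | 4.00 | 62 | 6 |

(readings scatter by 2 percentage points)



1. which of the two ends with the higher amount of target, in percent of the substrate charged ("neither" if they lie within 2 percentage points) (north-east / south / neither)
2. target at the end, in percent of the substrate charged, north-east
3. target at the end, in percent of the substrate charged, south

Do the two flasks get equal enzyme work? We scale each time by its loading over gamma's: south has 3.00 min and north-east 2.93 min. We call this the equivalent time, and both lie close to that gamma reading.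

Does equal equivalent time mean equal flasks? Epsilon's readings at 2.50 min and 3.00 min have equivalent times of 0.750 min and 0.900 min, on either side of gamma's reading at 0.833 min. Target reads 18% in each. But the gap in the balance, what is neither substrate nor target, reads 16.0% at epsilon's later reading against 9.00% in gamma, a read ratio of 1.78. Epsilon's stretch, real time over equivalent time, is 3.33, with a square root of 1.83. A scatter of 2 percentage points leaves that ratio loose, but we take the gap at equal equivalent time to grow as that root.

What is left for target? Gamma's gap at 3.00 min is 28.0%. Stretched, we reckon it at 62.6% in south and 32.7% in north-east. With substrate left between none and gamma's 14%, we expect south at 23.4% to 37.4% and north-east at 53.3% to 67.3%, so north-east wins.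

The forecast also says north-east, with 53% (47% to 58%) for north-east and 43% (34% to 50%) for south, on the ground that “a side loss exists that depends weakly on enzyme”, and its value for south stands higher than our range.

The flask gives 53.3% in north-east and 30.0% in south, so north-east ends higher.

    substrate + enzyme → target + enzyme, rate k1*[substrate]*[enzyme]/(1 + ([substrate]/Km1)) (6.10 mM, k = 8200 M⁻¹ s⁻¹)
    substrate + target → side product (k = 0.360 M⁻¹ s⁻¹)

South, at its equivalent time of 3.00 min, holds 65.6% side product, the gap we reckoned at 62.6%, with 4.5% substrate left. The neighbour is north-east read at 1.5 min. Its equivalent time is 1.10 min, between gamma's readings at 0.833 min and 1.50 min. Reading gamma's gap along a straight line between them gives 12.6%. North-east's stretch turns that into 14.7%. That neighbour holds 27.9% target, 59.8% substrate and 12.3% side product.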